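**Plan**

1. Retrosynthetic cuts: the C8–O ester bond (side-chain acid from the (S)-malic acid pool); the C8–C9 bond of ring B (carbonyl-ene closure); in ring A the bonds from C4, the carbon that carries C15, to C5 and C3 (one-carbon ring contraction in the retro sense, to a cyclopentanone); then C7–C11, C6–C7 and C1–C10 (two conjugate additions and an aldol on cyclopent-2-enone).
2. Forward order: cyclopentenone → trans-2,3-disubstituted cyclopentanone carrying C1, C6 and C7 → ring expansion to the six-membered ring A (β-keto ester, enol triflate, enoate) → ring B by type-2 carbonyl-ene closure → C8 inversion by oxidation/reduction, esterification, C12 oxidation, deprotection.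
3. Enabling feature: ring A (C1–C6) has its only branch, C15, on C4 next to C5, and C5 adjoins the ring-fusion carbon C6. This is the pattern of a 2-oxocyclohexane-1-carboxylate (C5=O, C4–CO2Et), which results when a CH(CO2Et) unit is inserted on the unsubstituted side of a 2,3-disubstituted cyclopentanone.
4. Stereochemistry: C1 by ligand-controlled copper-catalysed conjugate addition; C6 trans to C1 (aldol trapping, thermodynamic); C7 by cuprate addition anti to the C1 group on the (E)-alkylidene ketone; C8 by axial hydride delivery anti to the axial C7 chain; C3′ from the chiral pool.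

Key step: step 5

Assumption: cadinane numbering is used (ring A = C1–C6 with C15 on C4; ring B = C1, C6–C10 with C14 on C10; C11–C13 = three-carbon unit on C7; primed locants = acyl side chain; α = the face of H-6), and compounds 1, 2, 4, 5, 6, 14 and 24 are taken as purchasable.

Step 1
Reactants: 1 4-methoxybenzyl alcohol; 2 2,3-dibromopropene
Product: 3 2-bromoallyl 4-methoxybenzyl ether
Conditions: NaH, THF/DMF, 0 °C; then 2, 0 °C to rt
Reagents that add atoms: none
Why: Williamson ether synthesis, in which the sodium alkoxide of 1 displaces the allylic bromide of 2 (SN2) while the vinylic bromide stays untouched.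

Step 2
Reactants: 4 cyclopent-2-en-1-one; 5 isopropenylmagnesium bromide; 6 (tert-butyldimethylsilyloxy)acetaldehyde
Product: 8 (2S,3S)-2-[2-(tert-butyldimethylsilyloxy)-1-hydroxyethyl]-3-(prop-1-en-2-yl)cyclopentan-1-one (both carbinol epimers), via magnesium enolate 7 (not isolated)
Conditions: CuBr·SMe2 (5 mol %), (R)-1-[(SP)-2-(diphenylphosphino)ferrocenyl]ethyldicyclohexylphosphine or its enantiomer (6 mol %, the antipode that gives (S)-7), t-BuOMe, −75 °C; then 6, −75 °C; sat. aq. NH4Cl
Reagents that add atoms: none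
Why: Copper-catalysed enantioselective conjugate addition of an alkenyl Grignard reagent with a chiral ferrocenyl diphosphine should set C1, and the regiodefined magnesium enolate is trapped at C6 in an aldol addition anti to the new isopropenyl group (2,3-trans); the carbinol centre is removed in step 3.

Step 3
Reactants: 8 (2S,3S)-2-[2-(tert-butyldimethylsilyloxy)-1-hydroxyethyl]-3-(prop-1-en-2-yl)cyclopentan-1-one
Product: 10 (2E,3R)-2-[2-(tert-butyldimethylsilyloxy)ethylidene]-3-(prop-1-en-2-yl)cyclopentan-1-one, via mesylate 9 (not isolated)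
Conditions: MsCl, Et3N, DMAP (cat.), CH2Cl2, 0 °C to rt
Reagents that add atoms: none
Why: Mesylation and E1cB elimination complete an aldol condensation and should give the thermodynamically preferred (E)-alkylidene ketone with the C8 methylene syn to C1; the mild amine base at 0 °C is chosen to avoid deprotonation at the doubly allylic C1.

Step 4
Reactants: 3 2-bromoallyl 4-methoxybenzyl ether; 10 (2E,3R)-2-[2-(tert-butyldimethylsilyloxy)ethylidene]-3-(prop-1-en-2-yl)cyclopentan-1-one
Product: 13 (2S,3S)-2-{(2R)-1-(tert-butyldimethylsilyloxy)-3-[(4-methoxybenzyloxy)methyl]but-3-en-2-yl}-3-(prop-1-en-2-yl)cyclopentan-1-one, via alkenyllithium 11 (not isolated), via homocuprate 12 (not isolated)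
Conditions: 3 (2.4 equiv), t-BuLi (4.8 equiv), Et2O, −78 °C; CuBr·SMe2 (1.2 equiv), −78 °C; 10, −78 to −40 °C; sat. aq. NH4Cl; then DBU (cat.), CH2Cl2, rt
Reagents that add atoms: none
Why: Gilman cuprate 1,4-addition to the s-cis exocyclic enone, in which the reagent should attack C7 on the face opposite the C1 isopropenyl group (held out of the enone plane by A(1,3) strain with the (E)-CH2OTBS group), thereby setting C7, while the base equilibration leaves C6 trans to C1.

Step 5
Reactants: 13 (2S,3S)-2-{(2R)-1-(tert-butyldimethylsilyloxy)-3-[(4-methoxybenzyloxy)methyl]but-3-en-2-yl}-3-(prop-1-en-2-yl)cyclopentan-1-one; 14 ethyl diazoacetate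
Product: 15 ethyl (3S,4S)-3-{(2R)-1-(tert-butyldimethylsilyloxy)-3-[(4-methoxybenzyloxy)methyl]but-3-en-2-yl}-2-oxo-4-(prop-1-en-2-yl)cyclohexane-1-carboxylate (keto/enol mixture at C1 of the ring)
Conditions: 14 (1.5 equiv), BF3·OEt2 (1.2 equiv), CH2Cl2, −78 to 0 °C
Reagents that add atoms: none
Why: BF3 activates the C5 carbonyl, the diazo carbon of 14 adds to give a β-oxido diazonium betaine, and loss of N2 is coupled to a 1,2-shift of the ring bond anti to the leaving group, so that the CH(CO2Et) carbon (C4, carrying the future C15) is inserted between C5 and C3 and the five-membered ring becomes six-membered ring A. The closest known reaction type is the Lewis-acid-promoted homologation of cycloalkanones with diazoacetic esters (Tiffeneau–Demjanov-type ring expansion). No ring is closed by cyclisation; ring A arises by one-carbon insertion into the existing carbocycle. The only new stereocentre, C4, is configurationally labile (β-keto ester, largely enol or boron chelate) and is erased in step 6, whereas C1, C6 and C7 are not involved and C6 remains trans to C1 as the thermodynamic arrangement. The step needs migration of the unsubstituted methylene C3 and not of the tertiary C6; the known preference of this homologation for the less substituted carbon, reinforced by the bulky branched substituent on C6, should secure it, and chelation of the β-keto ester product should prevent a second insertion. The two 1,1-disubstituted alkenes are expected to survive because no metal carbene is formed, and the low temperature is chosen to spare the silyl and PMB ethers.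

Step 6
Reactants: 15 ethyl (3S,4S)-3-{(2R)-1-(tert-butyldimethylsilyloxy)-3-[(4-methoxybenzyloxy)methyl]but-3-en-2-yl}-2-oxo-4-(prop-1-en-2-yl)cyclohexane-1-carboxylate
Product: 16 ethyl (3S,4S)-3-{(2R)-1-(tert-butyldimethylsilyloxy)-3-[(4-methoxybenzyloxy)methyl]but-3-en-2-yl}-4-(prop-1-en-2-yl)-2-(trifluoromethylsulfonyloxy)cyclohex-1-ene-1-carboxylate
Conditions: NaH, THF, 0 °C; then PhNTf2, 0 °C to rt
Reagents that add atoms: N-phenylbis(trifluoromethanesulfonimide), O=S(=O)(N(c1ccccc1)S(=O)(=O)C(F)(F)F)C(F)(F)F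
Why: Enol triflate formation by O-sulfonylation of the sodium enolate of the β-keto ester, which lies between the two carbonyls and therefore fixes the double bond at C4=C5 while removing the labile C4 centre.

Step 7
Reactants: 16 the enol triflate
Product: 17 ethyl (3S,4S)-3-{(2R)-1-(tert-butyldimethylsilyloxy)-3-[(4-methoxybenzyloxy)methyl]but-3-en-2-yl}-4-(prop-1-en-2-yl)cyclohex-1-ene-1-carboxylate
Conditions: Pd(OAc)2 (5 mol %), PPh3 (10 mol %), HCO2H, n-Bu3N, DMF, 60 °C
Reagents that add atoms: none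
Why: Palladium-catalysed formate reduction of an enol triflate (oxidative addition of zerovalent palladium, formate exchange, loss of CO2, C–H reductive elimination) should give the C4=C5 enoate without touching the isolated alkenes or C6.

Step 8
Reactants: 17 the silyl-protected enoate
Product: 18 ethyl (3S,4S)-3-{(2R)-1-hydroxy-3-[(4-methoxybenzyloxy)methyl]but-3-en-2-yl}-4-(prop-1-en-2-yl)cyclohex-1-ene-1-carboxylate
Conditions: HF·pyridine, pyridine, THF, 0 °C to rt
Reagents that add atoms: none
Why: Fluoride-mediated desilylation of the primary silyl ether, with the PMB ether and the enoate stable to buffered HF·pyridine.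

Step 9
Reactants: 18 the primary alcohol
Product: 19 ethyl (3S,4S)-3-{(2R)-3-[(4-methoxybenzyloxy)methyl]-1-oxobut-3-en-2-yl}-4-(prop-1-en-2-yl)cyclohex-1-ene-1-carboxylate
Conditions: Dess–Martin periodinane, pyridine, CH2Cl2, 0 °C; used crude
Reagents that add atoms: none
Why: Dess–Martin oxidation under pyridine buffering should give the α-branched β,γ-unsaturated aldehyde without epimerising C7.

Step 10
Reactants: 19 the aldehyde
Product: 20 ethyl (1S,6S,7R,8S)-8-hydroxy-12-(4-methoxybenzyloxy)cadina-4,10(14),11(13)-trien-15-oate (8α-OH)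
Conditions: Me2AlCl (2.5 equiv), CH2Cl2, −78 °C; aq. Rochelle salt
Reagents that add atoms: none
Why: Type-2 intramolecular carbonyl-ene reaction, in which C8 bonds to the CH2 terminus of the C1 isopropenyl group through a trans-decalin-like chair with the C7 chain axial and the aluminium-bound oxygen axial (as required for hydrogen transfer from the methyl group), closing ring B with the exocyclic C10 methylene and giving the 8α (axial) alcohol that is corrected in steps 11 and 12.

Step 11
Reactants: 20 the 8α-alcohol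
Product: 21 ethyl (1S,6S,7R)-12-(4-methoxybenzyloxy)-8-oxocadina-4,10(14),11(13)-trien-15-oate
Conditions: Dess–Martin periodinane, pyridine, CH2Cl2, 0 °C; filtered, used crude
Reagents that add atoms: none
Why: Dess–Martin oxidation of the hindered axial alcohol under non-basic conditions, the β,γ-unsaturated ketone being carried on without purification to avoid enolisation toward C7 or C9.

Step 12
Reactants: 21 the C8 ketone
Product: 22 (1S,6S,7R,8R)-12-(4-methoxybenzyloxy)cadina-4,10(14),11(13)-triene-8,15-diol (8β-OH)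
Conditions: i-Bu2AlH (5 equiv), CH2Cl2, −78 °C; aq. Rochelle salt
Reagents that add atoms: none
Why: Hydride reduction in which the enoate is reduced 1,2 to the C15 allylic alcohol and the ketone is attacked along the axial trajectory from the α face, anti to the axial C7 chain that blocks equatorial approach, so that the 8β (equatorial) alcohol cis to the C7 substituent should result.

Step 13
Reactants: 22 the diol
Product: 23 (1S,6S,7R,8R)-15-(tert-butyldimethylsilyloxy)-12-(4-methoxybenzyloxy)cadina-4,10(14),11(13)-trien-8-ol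
Conditions: TBSCl (1.05 equiv), imidazole, CH2Cl2, 0 °C
Reagents that add atoms: tert-butyldimethylsilyl chloride, CC(C)(C)[Si](C)(C)Cl
Why: Selective silylation of the primary allylic alcohol over the hindered secondary C8 alcohol on steric grounds.

Step 14
Reactants: 24 methyl (S)-2-(2,2-dimethyl-1,3-dioxolan-4-yl)acetate
Product: 27 methyl 2-[(4S)-2,2-dimethyl-1,3-dioxolan-4-yl]prop-2-enoate, via Mannich base 25 (not isolated), via methiodide 26 (not isolated)
Conditions: i-Pr2NH, n-BuLi, THF, −78 °C; Eschenmoser's salt, −78 °C to rt; then MeI, MeOH, rt; then DBU, CH2Cl2, rt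
Reagents that add atoms: N,N-dimethylmethyleneiminium iodide (Eschenmoser's salt), C=[N+](C)C.[I-]
Why: α-Methylenation of an ester by Mannich reaction of its lithium enolate, N-methylation and E1cB elimination, with the enolate kept at −78 °C to avoid β-elimination of the dioxolane oxygen and the chiral-pool stereocentre not involved.

Step 15
Reactants: 27 methyl 2-[(4S)-2,2-dimethyl-1,3-dioxolan-4-yl]prop-2-enoate
Product: 28 2-[(4S)-2,2-dimethyl-1,3-dioxolan-4-yl]prop-2-enoic acid
Conditions: LiOH, THF/H2O, 0 °C; then 1 M HCl to pH 3–4, 0 °C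
Reagents that add atoms: lithium hydroxide, [Li+].[OH-]
Why: Saponification of the methyl ester at 0 °C, the acetonide being base-stable and the brief cold acidification chosen to spare it.

Step 16
Reactants: 23 (1S,6S,7R,8R)-15-(tert-butyldimethylsilyloxy)-12-(4-methoxybenzyloxy)cadina-4,10(14),11(13)-trien-8-ol; 28 2-[(4S)-2,2-dimethyl-1,3-dioxolan-4-yl]prop-2-enoic acid
Product: 30 (1S,6S,7R,8R)-15-(tert-butyldimethylsilyloxy)-12-(4-methoxybenzyloxy)cadina-4,10(14),11(13)-trien-8-yl 2-[(4S)-2,2-dimethyl-1,3-dioxolan-4-yl]prop-2-enoate, via mixed anhydride 29 (not isolated)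
Conditions: 28, 2,4,6-trichlorobenzoyl chloride, Et3N, THF, rt; then 23, DMAP, toluene, rt
Reagents that add atoms: none
Why: Yamaguchi esterification through the mixed anhydride with DMAP catalysis should acylate the equatorial C8 alcohol with retention at C8 and without touching C3′.

Step 17
Reactants: 30 the fully protected ester
Product: 31 (1S,6S,7R,8R)-15-(tert-butyldimethylsilyloxy)-12-hydroxycadina-4,10(14),11(13)-trien-8-yl 2-[(4S)-2,2-dimethyl-1,3-dioxolan-4-yl]prop-2-enoate
Conditions: DDQ, CH2Cl2/pH 7 phosphate buffer, 0 °C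
Reagents that add atoms: none
Why: Oxidative cleavage of the PMB ether (single-electron oxidation of the electron-rich arene, hydrolysis of the oxocarbenium ion), to which the silyl ether, acetonide and alkenes are inert.

Step 18
Reactants: 31 the C12 allylic alcohol
Product: 33 (1S,6S,7R,8R)-15-(tert-butyldimethylsilyloxy)-8-{2-[(4S)-2,2-dimethyl-1,3-dioxolan-4-yl]prop-2-enoyloxy}cadina-4,10(14),11(13)-trien-12-oic acid, via enal 32 (not isolated)
Conditions: Dess–Martin periodinane, pyridine, CH2Cl2, 0 °C; then NaClO2, NaH2PO4, 2-methyl-2-butene, t-BuOH/H2O, 0 °C to rt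
Reagents that add atoms: sodium chlorite, [Na+].[O-]Cl=O
Why: Dess–Martin oxidation of the allylic alcohol to the 2-substituted acrolein followed by Pinnick oxidation with a hypochlorite scavenger should give the acrylic acid without affecting the other alkenes.

Step 19
Reactants: 33 the protected acid
Product: 34 (1S,6S,7R,8R)-8-[(3S)-3,4-dihydroxy-2-methylenebutanoyloxy]-15-hydroxycadina-4,10(14),11(13)-trien-12-oic acid (CNP0460913.2)
Conditions: AcOH/H2O/THF (3:1:1), 40 °C
Reagents that add atoms: none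
Why: Mild acid hydrolysis removes the acetonide and the primary allylic silyl ether in one operation, the weak acid being chosen to avoid lactonisation of the dihydroxy ester and migration of the exocyclic alkene.

**Compound list**

1 | 4-methoxybenzyl alcohol | COc1ccc(CO)cc1 | starting material
2 | 2,3-dibromopropene | C=C(Br)CBr | starting material
3 | 2-bromoallyl 4-methoxybenzyl ether | C=C(Br)COCc1ccc(OC)cc1 | intermediate
4 | cyclopent-2-en-1-one | O=C1C=CCC1 | starting material
5 | isopropenylmagnesium bromide | C=C(C)[Mg]Br | starting material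
6 | (tert-butyldimethylsilyloxy)acetaldehyde | O=CCO[Si](C)(C)C(C)(C)C | starting material
7 | bromomagnesium (3S)-3-(prop-1-en-2-yl)cyclopent-1-en-1-olate | Br[Mg]OC1=C[C@@H](C(C)=C)CC1 | intermediate (not isolated)
8 | (2S,3S)-2-[2-(tert-butyldimethylsilyloxy)-1-hydroxyethyl]-3-(prop-1-en-2-yl)cyclopentan-1-one | O=C1[C@H](C(O)CO[Si](C)(C)C(C)(C)C)[C@@H](C(C)=C)CC1 | intermediate
9 | methanesulfonate of 8 | O=C1[C@H](C(OS(C)(=O)=O)CO[Si](C)(C)C(C)(C)C)[C@@H](C(C)=C)CC1 | intermediate (not isolated)
10 | (2E,3R)-2-[2-(tert-butyldimethylsilyloxy)ethylidene]-3-(prop-1-en-2-yl)cyclopentan-1-one | O=C1/C(=C/CO[Si](C)(C)C(C)(C)C)[C@@H](C(C)=C)CC1 | intermediate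
11 | [3-(4-methoxybenzyloxy)prop-1-en-2-yl]lithium | [Li]C(=C)COCc1ccc(OC)cc1 | intermediate (not isolated)
12 | lithium bis[3-(4-methoxybenzyloxy)prop-1-en-2-yl]cuprate | [Li+].C=C(COCc1ccc(OC)cc1)[Cu-]C(=C)COCc1ccc(OC)cc1 | intermediate (not isolated)
13 | (2S,3S)-2-{(2R)-1-(tert-butyldimethylsilyloxy)-3-[(4-methoxybenzyloxy)methyl]but-3-en-2-yl}-3-(prop-1-en-2-yl)cyclopentan-1-one | O=C1[C@H]([C@@H](CO[Si](C)(C)C(C)(C)C)C(=C)COCc2ccc(OC)cc2)[C@@H](C(C)=C)CC1 | intermediate
14 | ethyl diazoacetate | CCOC(=O)C=[N+]=[N-] | starting material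
15 | ethyl (3S,4S)-3-{(2R)-1-(tert-butyldimethylsilyloxy)-3-[(4-methoxybenzyloxy)methyl]but-3-en-2-yl}-2-oxo-4-(prop-1-en-2-yl)cyclohexane-1-carboxylate | CCOC(=O)C1C(=O)[C@H]([C@@H](CO[Si](C)(C)C(C)(C)C)C(=C)COCc2ccc(OC)cc2)[C@@H](C(C)=C)CC1 | intermediate
16 | ethyl (3S,4S)-3-{(2R)-1-(tert-butyldimethylsilyloxy)-3-[(4-methoxybenzyloxy)methyl]but-3-en-2-yl}-4-(prop-1-en-2-yl)-2-(trifluoromethylsulfonyloxy)cyclohex-1-ene-1-carboxylate | CCOC(=O)C1=C(OS(=O)(=O)C(F)(F)F)[C@H]([C@@H](CO[Si](C)(C)C(C)(C)C)C(=C)COCc2ccc(OC)cc2)[C@@H](C(C)=C)CC1 | intermediate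
17 | ethyl (3S,4S)-3-{(2R)-1-(tert-butyldimethylsilyloxy)-3-[(4-methoxybenzyloxy)methyl]but-3-en-2-yl}-4-(prop-1-en-2-yl)cyclohex-1-ene-1-carboxylate | CCOC(=O)C1=C[C@H]([C@@H](CO[Si](C)(C)C(C)(C)C)C(=C)COCc2ccc(OC)cc2)[C@@H](C(C)=C)CC1 | intermediate
18 | ethyl (3S,4S)-3-{(2R)-1-hydroxy-3-[(4-methoxybenzyloxy)methyl]but-3-en-2-yl}-4-(prop-1-en-2-yl)cyclohex-1-ene-1-carboxylate | CCOC(=O)C1=C[C@H]([C@@H](CO)C(=C)COCc2ccc(OC)cc2)[C@@H](C(C)=C)CC1 | intermediate
19 | ethyl (3S,4S)-3-{(2R)-3-[(4-methoxybenzyloxy)methyl]-1-oxobut-3-en-2-yl}-4-(prop-1-en-2-yl)cyclohex-1-ene-1-carboxylate | CCOC(=O)C1=C[C@H]([C@@H](C=O)C(=C)COCc2ccc(OC)cc2)[C@@H](C(C)=C)CC1 | intermediate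
20 | ethyl (1S,6S,7R,8S)-8-hydroxy-12-(4-methoxybenzyloxy)cadina-4,10(14),11(13)-trien-15-oate | C=C(COCc3ccc(OC)cc3)[C@H]1[C@H]2C=C(C(=O)OCC)CC[C@@H]2C(=C)C[C@@H]1O | intermediate
21 | ethyl (1S,6S,7R)-12-(4-methoxybenzyloxy)-8-oxocadina-4,10(14),11(13)-trien-15-oate | C=C(COCc3ccc(OC)cc3)[C@H]1[C@H]2C=C(C(=O)OCC)CC[C@@H]2C(=C)CC1=O | intermediate
22 | (1S,6S,7R,8R)-12-(4-methoxybenzyloxy)cadina-4,10(14),11(13)-triene-8,15-diol | C=C(COCc3ccc(OC)cc3)[C@H]1[C@H]2C=C(CO)CC[C@@H]2C(=C)C[C@H]1O | intermediate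
23 | (1S,6S,7R,8R)-15-(tert-butyldimethylsilyloxy)-12-(4-methoxybenzyloxy)cadina-4,10(14),11(13)-trien-8-ol | C=C(COCc3ccc(OC)cc3)[C@H]1[C@H]2C=C(CO[Si](C)(C)C(C)(C)C)CC[C@@H]2C(=C)C[C@H]1O | intermediate
24 | methyl (S)-2-(2,2-dimethyl-1,3-dioxolan-4-yl)acetate | COC(=O)C[C@H]1COC(C)(C)O1 | starting material
25 | methyl 3-(dimethylamino)-2-[(4S)-2,2-dimethyl-1,3-dioxolan-4-yl]propanoate | COC(=O)C(CN(C)C)[C@H]1COC(C)(C)O1 | intermediate (not isolated)
26 | {2-[(4S)-2,2-dimethyl-1,3-dioxolan-4-yl]-3-methoxy-3-oxopropyl}trimethylammonium iodide | COC(=O)C(C[N+](C)(C)C)[C@H]1COC(C)(C)O1.[I-] | intermediate (not isolated)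
27 | methyl 2-[(4S)-2,2-dimethyl-1,3-dioxolan-4-yl]prop-2-enoate | COC(=O)C(=C)[C@H]1COC(C)(C)O1 | intermediate
28 | 2-[(4S)-2,2-dimethyl-1,3-dioxolan-4-yl]prop-2-enoic acid | OC(=O)C(=C)[C@H]1COC(C)(C)O1 | intermediate
29 | 2-[(4S)-2,2-dimethyl-1,3-dioxolan-4-yl]prop-2-enoic 2,4,6-trichlorobenzoic anhydride | C=C(C(=O)OC(=O)c1c(Cl)cc(Cl)cc1Cl)[C@H]1COC(C)(C)O1 | intermediate (not isolated)
30 | (1S,6S,7R,8R)-15-(tert-butyldimethylsilyloxy)-12-(4-methoxybenzyloxy)cadina-4,10(14),11(13)-trien-8-yl 2-[(4S)-2,2-dimethyl-1,3-dioxolan-4-yl]prop-2-enoate | C=C(COCc3ccc(OC)cc3)[C@H]1[C@H]2C=C(CO[Si](C)(C)C(C)(C)C)CC[C@@H]2C(=C)C[C@H]1OC(=O)C(=C)[C@H]4COC(C)(C)O4 | intermediate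
31 | (1S,6S,7R,8R)-15-(tert-butyldimethylsilyloxy)-12-hydroxycadina-4,10(14),11(13)-trien-8-yl 2-[(4S)-2,2-dimethyl-1,3-dioxolan-4-yl]prop-2-enoate | C=C(CO)[C@H]1[C@H]2C=C(CO[Si](C)(C)C(C)(C)C)CC[C@@H]2C(=C)C[C@H]1OC(=O)C(=C)[C@H]3COC(C)(C)O3 | intermediate
32 | (1S,6S,7R,8R)-15-(tert-butyldimethylsilyloxy)-12-oxocadina-4,10(14),11(13)-trien-8-yl 2-[(4S)-2,2-dimethyl-1,3-dioxolan-4-yl]prop-2-enoate | C=C(C=O)[C@H]1[C@H]2C=C(CO[Si](C)(C)C(C)(C)C)CC[C@@H]2C(=C)C[C@H]1OC(=O)C(=C)[C@H]3COC(C)(C)O3 | intermediate (not isolated)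
33 | (1S,6S,7R,8R)-15-(tert-butyldimethylsilyloxy)-8-{2-[(4S)-2,2-dimethyl-1,3-dioxolan-4-yl]prop-2-enoyloxy}cadina-4,10(14),11(13)-trien-12-oic acid | C=C(C(=O)O)[C@H]1[C@H]2C=C(CO[Si](C)(C)C(C)(C)C)CC[C@@H]2C(=C)C[C@H]1OC(=O)C(=C)[C@H]3COC(C)(C)O3 | intermediate
34 | (1S,6S,7R,8R)-8-[(3S)-3,4-dihydroxy-2-methylenebutanoyloxy]-15-hydroxycadina-4,10(14),11(13)-trien-12-oic acid (CNP0460913.2) | C=C(C(=O)O)[C@H]1[C@H]2C=C(CO)CC[C@@H]2C(=C)C[C@H]1OC(=O)C(=C)[C@H](O)CO | target

**Step count and risks**

Total step count: 19. Longest linear sequence: 16 steps (steps 2–13 and 16–19, from cyclopent-2-en-1-one).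

Step 5 (key ring expansion). What may go wrong is migration of the substituted carbon C6 in competition with C3, or Lewis-acid-triggered side reactions before the diazo ester has added (carbonyl-ene closure of the activated ketone onto the isopropenyl group, loss of the silyl or PMB ether). The fallback sets out from 13 and comes back at 17. Homologation with trimethylsilyldiazomethane and AlMe3 in CH2Cl2 at −78 °C, a variant known to move the less substituted carbon, should give (2S,3S)-2-{(2R)-1-(tert-butyldimethylsilyloxy)-3-[(4-methoxybenzyloxy)methyl]but-3-en-2-yl}-3-(prop-1-en-2-yl)-6-(trimethylsilyl)cyclohexan-1-one F1. K2CO3 in MeOH removes the silyl group to give the corresponding cyclohexanone, (2S,3S)-2-{(2R)-1-(tert-butyldimethylsilyloxy)-3-[(4-methoxybenzyloxy)methyl]but-3-en-2-yl}-3-(prop-1-en-2-yl)cyclohexan-1-one F2. Its kinetic lithium enolate (LDA, THF, −78 °C, deprotonation at the unhindered C4) is trapped with N-phenylbis(trifluoromethanesulfonimide) as the enol triflate, (5S,6S)-6-{(2R)-1-(tert-butyldimethylsilyloxy)-3-[(4-methoxybenzyloxy)methyl]but-3-en-2-yl}-5-(prop-1-en-2-yl)cyclohex-1-en-1-yl trifluoromethanesulfonate F3. Palladium-catalysed ethoxycarbonylation (Pd(OAc)2, PPh3, CO, EtOH, Et3N, DMF) then brings in C15 and gives 17. Ring A still arises by one-carbon expansion, but C15 is introduced separately through a regiodefined enolate.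

Step 4 (second conjugate addition). What may go wrong is insufficient facial discrimination at C7, or electron transfer from the cuprate to the γ-silyloxy enone with loss of silanolate instead of addition. The fallback sets out from 3 and 10 and comes back at 13. The alkenyllithium 11 is quenched with 2-isopropoxy-4,4,5,5-tetramethyl-1,3,2-dioxaborolane to give the pinacol boronate 2-[3-(4-methoxybenzyloxy)prop-1-en-2-yl]-4,4,5,5-tetramethyl-1,3,2-dioxaborolane F4. This is added to 10 in a Hayashi–Miyaura reaction ([Rh(cod)Cl]2, (R)- or (S)-BINAP, KOH, dioxane/H2O, 50 °C). Carbometalation by an alkenylrhodium species under control of the chiral diphosphine replaces pure substrate control, and no electron-transfer pathway is open.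

Step 12 (reduction of ketone 21). What may go wrong is enolisation of the β,γ-unsaturated ketone before reduction (epimerisation at C7, migration of the C10 methylene into conjugation), or hydride delivery from the β face. The fallback sets out from 20, avoids the ketone and comes back at 30. i-Bu2AlH reduces only the ester of 20 to (1S,6S,7R,8S)-12-(4-methoxybenzyloxy)cadina-4,10(14),11(13)-triene-8,15-diol F5. The primary alcohol is silylated (TBSCl, imidazole) to give (1S,6S,7R,8S)-15-(tert-butyldimethylsilyloxy)-12-(4-methoxybenzyloxy)cadina-4,10(14),11(13)-trien-8-ol F6. A Mitsunobu esterification with acid 28 (PPh3, diisopropyl azodicarboxylate, toluene, 0 °C) then inverts C8 and gives 30 directly.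

Further compounds
F1 | step 5 | (2S,3S)-2-{(2R)-1-(tert-butyldimethylsilyloxy)-3-[(4-methoxybenzyloxy)methyl]but-3-en-2-yl}-3-(prop-1-en-2-yl)-6-(trimethylsilyl)cyclohexan-1-one | C[Si](C)(C)C1C(=O)[C@H]([C@@H](CO[Si](C)(C)C(C)(C)C)C(=C)COCc2ccc(OC)cc2)[C@@H](C(C)=C)CC1
F2 | step 5 | (2S,3S)-2-{(2R)-1-(tert-butyldimethylsilyloxy)-3-[(4-methoxybenzyloxy)methyl]but-3-en-2-yl}-3-(prop-1-en-2-yl)cyclohexan-1-one | C1C(=O)[C@H]([C@@H](CO[Si](C)(C)C(C)(C)C)C(=C)COCc2ccc(OC)cc2)[C@@H](C(C)=C)CC1
F3 | step 5 | (5S,6S)-6-{(2R)-1-(tert-butyldimethylsilyloxy)-3-[(4-methoxybenzyloxy)methyl]but-3-en-2-yl}-5-(prop-1-en-2-yl)cyclohex-1-en-1-yl trifluoromethanesulfonate | C1=C(OS(=O)(=O)C(F)(F)F)[C@H]([C@@H](CO[Si](C)(C)C(C)(C)C)C(=C)COCc2ccc(OC)cc2)[C@@H](C(C)=C)CC1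
F4 | step 4 | 2-[3-(4-methoxybenzyloxy)prop-1-en-2-yl]-4,4,5,5-tetramethyl-1,3,2-dioxaborolane | C=C(COCc1ccc(OC)cc1)B1OC(C)(C)C(C)(C)O1
F5 | step 12 | (1S,6S,7R,8S)-12-(4-methoxybenzyloxy)cadina-4,10(14),11(13)-triene-8,15-diol | C=C(COCc3ccc(OC)cc3)[C@H]1[C@H]2C=C(CO)CC[C@@H]2C(=C)C[C@@H]1O
F6 | step 12 | (1S,6S,7R,8S)-15-(tert-butyldimethylsilyloxy)-12-(4-methoxybenzyloxy)cadina-4,10(14),11(13)-trien-8-ol | C=C(COCc3ccc(OC)cc3)[C@H]1[C@H]2C=C(CO[Si](C)(C)C(C)(C)C)CC[C@@H]2C(=C)C[C@@H]1O
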